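**Retrosynthetic overview**
- Target ⇐ its tert-butyl ester ⇐ (Z)-enol triflate + AcOCH2–Zn reagent (C13–C16 coupling; alkene geometry comes from the Z-triflate).
- Exocyclic 8(17)-alkene ⇐ tertiary C8–OH (dehydration); 8-hydroxy β-keto ester ⇐ 2-methoxy δ-lactone + tert-butyl acetate enolate (C13–C14 Claisen opening).
- Key disconnection: C2–OMe ⇐ C2–H of the saturated tricyclic δ-lactone (site- and face-selective C–H methoxylation; the lactone oxygen masks the later alkene).
- δ-Lactone ⇐ farnesylacetic acid by one enantioselective cationic cascade (ring A closes first, then ring B, then the temporary δ-lactone ring) ⇐ farnesyl bromide + acetic acid.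

Assumption: labdane numbering (C1–C20) is used in names and comments; the target is read as the ent-labdane (2R,5R,9R,10R,13Z), and (2E,6E)-farnesyl bromide is taken as a catalogue compound.

**Step 1**
Reactants: 1 (2E,6E)-farnesyl bromide; 2 acetic acid
Product: 4 (4E,8E)-5,9,13-trimethyltetradeca-4,8,12-trienoic acid (farnesylacetic acid), via dilithium acetate dianion 3 (not isolated)
Conditions: 2 (3 equiv), LDA (6 equiv), THF–DMPU, 0 to 40 °C; then 1, 0 °C to rt; aq HCl work-up
Reagents that add atoms: none
Why: Carboxylic acid dianion alkylation (SN2) at the primary allylic bromide occurs at the α-carbon without allylic transposition, so both E-alkenes are kept; no stereocentre is formed.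

**Step 2**
Reactants: 4 farnesylacetic acid
Product: 5 ent-ambreinolide, (5R,8S,9S,10R)-14,15,16-trinorlabdan-13,8-olide (trans-decalin δ-lactone; C8–O and C9–C11 trans-diequatorial; C17 methyl cis to C20 methyl)
Conditions: (S)-LBA [(S)-2-(2-fluorobenzyloxy)-2'-hydroxy-1,1'-binaphthyl·SnCl4, 2 equiv, ligand recovered], toluene, −78 °C, 48 h; then CF3CO2H·SnCl4, −78 °C; recrystallise (hexane) to ≥99% ee
Reagents that add atoms: none
Why: Enantioselective protonative polyene cyclisation with a Lewis acid-assisted chiral Brønsted acid: face-selective protonation of the isopropylidene, chair–chair anti-additions across the two E-alkenes and capture of the C8 cation by the carboxyl oxygen set C5, C10, C9 and C8 in one cascade (relative configuration from the E-alkenes, absolute sense from the (S)-ligand, the mirror image of the (R)-LBA that gives the natural series, as in the homofarnesic acid to sclareolide case).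

**Step 3**
Reactants: 5 ent-ambreinolide
Product: 6 (2R,5R,8S,9S,10R)-2-methoxy-14,15,16-trinorlabdan-13,8-olide (OMe equatorial, trans to the C10 methyl)
Conditions: N-fluoro-N-tert-butyl-3,5-bis(trifluoromethyl)benzamide (1.5 equiv), Me3SiOMe (2.5 equiv), [Cu(MeCN)4]PF6 (10 mol %), bathophenanthroline (12 mol %), PhCF3, 40 °C
Reagents that add atoms: methoxytrimethylsilane CO[Si](C)(C)C
Why: Proposed new method: copper-catalysed amidyl-radical-relay C(sp3)–H methoxylation of an unactivated methylene. Cu(I) reduces the N–F amide to Cu(II)–F and a bulky electrophilic amidyl radical; this abstracts the equatorial C2–H, the only methylene flanked by two CH2 groups and remote from the lactone (the site known from amidyl-radical halogenation of sclareolide); Me3SiOMe converts Cu(II)–F into Cu(II)–OMe (Si–F formation); the C2 radical is captured by Cu(II)–OMe on the face away from the two syn-axial methyls (C10-Me and axial 4-Me), and C–O reductive elimination from Cu(III) gives the equatorial 2R ether and returns Cu(I). The closest known reaction types are Cu/N–F radical-relay benzylic C–H etherification and cyanation (Kharasch–Sosnovsky-type radical capture by Cu(II)).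

**Step 4**
Reactants: 6 2-methoxy lactone; 7 tert-butyl acetate
Product: 9 tert-butyl (2R,5R,8S,9S,10R)-8-hydroxy-2-methoxy-13-oxo-16-norlabdan-15-oate, via tert-butyl lithioacetate 8 (not isolated)
Conditions: 7 (3 equiv), LDA (3 equiv), THF, −78 °C; add 6, −78 to −30 °C; aq NH4Cl
Reagents that add atoms: none
Why: Crossed Claisen condensation of an ester enolate with a lactone: the enolate adds to the unhindered δ-lactone carbonyl, the tertiary C8 alkoxide is expelled and the β-keto ester is protected from over-addition as its enolate; no stereocentre is touched.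

**Step 5**
Reactants: 9 β-keto ester
Product: 10 tert-butyl (2R,5R,8S,9S,10R,13Z)-8-hydroxy-2-methoxy-13-(trifluoromethylsulfonyloxy)-16-norlabd-13-en-15-oate
Conditions: Tf2O (1.5 equiv), sat. aq LiOH, toluene, 5 °C, 15 min
Reagents that add atoms: triflic anhydride O=S(=O)(OS(=O)(=O)C(F)(F)F)C(F)(F)F
Why: Z-selective enol triflation of a β-keto ester: the lithium-chelated (Z)-enolate is O-sulfonylated, which fixes the C13=C14 geometry (OTf cis to the ester), and the tertiary alcohol is not triflated in the aqueous biphasic medium.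

**Step 6**
Reactants: 10 hydroxy enol triflate
Product: 11 tert-butyl (2R,5R,9R,10R,13Z)-2-methoxy-13-(trifluoromethylsulfonyloxy)-16-norlabda-8(17),13-dien-15-oate
Conditions: SOCl2 (1.5 equiv), pyridine (6 equiv), CH2Cl2, −78 to −40 °C
Reagents that add atoms: none
Why: E2 dehydration through the chlorosulfite: the equatorial C8–O bond has no anti-periplanar ring hydrogen, only those of the C17 methyl, so the exocyclic 8(17)-alkene forms (known behaviour of 8-hydroxylabdanes); the C8 stereocentre is removed and C9 is untouched.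

**Step 7**
Reactants: 11 dienyl triflate; 12 bromomethyl acetate
Product: 14 tert-butyl (2R,5R,9R,10R,13Z)-16-acetoxy-2-methoxylabda-8(17),13-dien-15-oate, via (acetoxymethyl)zinc bromide 13 (not isolated)
Conditions: 12 (3 equiv), Zn dust, LiCl, THF, 25 °C; then 11, Pd(PPh3)4 (5 mol %), THF, 40 °C
Reagents that add atoms: none
Why: Negishi cross-coupling of an alkenyl triflate with an α-acyloxyalkylzinc halide proceeds with retention of alkene geometry, so CH2OAc ends up cis to the ester (13Z); no stereocentre is formed.

**Step 8**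
Reactants: 14 tert-butyl ester
Product: 15 (2Z)-3-(acetoxymethyl)-5-[(1R,4aR,7R,8aR)-7-methoxy-5,5,8a-trimethyl-2-methylidenedecahydronaphthalen-1-yl]pent-2-enoic acid (target)
Conditions: TMSOTf (3 equiv), 2,6-lutidine (4.5 equiv), CH2Cl2, 0 °C; then pH 4 aqueous work-up
Reagents that add atoms: none
Why: Silyl triflate-mediated tert-butyl ester cleavage (loss of isobutene to the silyl ester, hydrolysed on work-up) under buffered non-protic conditions spares the allylic acetate, the methyl ether and the exocyclic alkene, and the acetate blocks lactonisation to the butenolide.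

**Compound list**
1 | (2E,6E)-farnesyl bromide | CC(C)=CCC/C(C)=C/CC/C(C)=C/CBr | starting material
2 | acetic acid | CC(=O)O | starting material
3 | dilithium acetate dianion | [Li+].[Li+].[CH2-]C([O-])=O | intermediate
4 | (4E,8E)-5,9,13-trimethyltetradeca-4,8,12-trienoic acid (farnesylacetic acid) | CC(C)=CCC/C(C)=C/CC/C(C)=C/CCC(=O)O | intermediate
5 | ent-ambreinolide, (5R,8S,9S,10R)-14,15,16-trinorlabdan-13,8-olide | O=C1CC[C@@H]2[C@](C)(CC[C@@H]3C(C)(C)CCC[C@]32C)O1 | intermediate
6 | (2R,5R,8S,9S,10R)-2-methoxy-14,15,16-trinorlabdan-13,8-olide | O=C1CC[C@@H]2[C@](C)(CC[C@@H]3C(C)(C)C[C@@H](OC)C[C@]32C)O1 | intermediate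
7 | tert-butyl acetate | CC(=O)OC(C)(C)C | starting material
8 | tert-butyl lithioacetate (lithium enolate of 7) | [Li+].[CH2-]C(=O)OC(C)(C)C | intermediate
9 | tert-butyl (2R,5R,8S,9S,10R)-8-hydroxy-2-methoxy-13-oxo-16-norlabdan-15-oate | CC(C)(C)OC(=O)CC(=O)CC[C@@H]1[C@@](C)(O)CC[C@@H]2C(C)(C)C[C@@H](OC)C[C@]21C | intermediate
10 | tert-butyl (2R,5R,8S,9S,10R,13Z)-8-hydroxy-2-methoxy-13-(trifluoromethylsulfonyloxy)-16-norlabd-13-en-15-oate | CC(C)(C)OC(=O)/C=C(\OS(=O)(=O)C(F)(F)F)CC[C@@H]1[C@@](C)(O)CC[C@@H]2C(C)(C)C[C@@H](OC)C[C@]21C | intermediate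
11 | tert-butyl (2R,5R,9R,10R,13Z)-2-methoxy-13-(trifluoromethylsulfonyloxy)-16-norlabda-8(17),13-dien-15-oate | CC(C)(C)OC(=O)/C=C(\OS(=O)(=O)C(F)(F)F)CC[C@@H]1C(=C)CC[C@@H]2C(C)(C)C[C@@H](OC)C[C@]21C | intermediate
12 | bromomethyl acetate | CC(=O)OCBr | starting material
13 | (acetoxymethyl)zinc bromide | CC(=O)OC[Zn]Br | intermediate
14 | tert-butyl (2R,5R,9R,10R,13Z)-16-acetoxy-2-methoxylabda-8(17),13-dien-15-oate | CC(C)(C)OC(=O)/C=C(\COC(C)=O)CC[C@@H]1C(=C)CC[C@@H]2C(C)(C)C[C@@H](OC)C[C@]21C | intermediate
15 | (2Z)-3-(acetoxymethyl)-5-[(1R,4aR,7R,8aR)-7-methoxy-5,5,8a-trimethyl-2-methylidenedecahydronaphthalen-1-yl]pent-2-enoic acid | C=C1CC[C@@H]2C(C)(C)C[C@@H](OC)C[C@@]2(C)[C@@H]1CC/C(=C/C(=O)O)COC(C)=O | target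

**Total step count:** 8. **Longest linear sequence:** 8 steps (1 to 15).

**Steps most likely to fail**

Step 3 (new C–H methoxylation). The risks are hydrogen abstraction from the methoxy source, copper-mediated oxidative elimination of the C2 radical to an alkene, and some C3 isomer. The fallback uses known chemistry and sets out from 5. The established C2-selective methylene oxidation of this ring type (quinuclidine-mediated anodic oxidation under O2, or Fe(PDP)/H2O2/AcOH) gives the 2-oxo lactone F1. An equilibrating Meerwein–Ponndorf–Verley reduction (Al(OiPr)3, iPrOH, toluene, reflux) then gives the equatorial 2-alcohol F2, favoured because the axial epimer suffers two syn-axial methyl/OH contacts. O-Methylation (MeOTf, 2,6-di-tert-butyl-4-methylpyridine, CH2Cl2) brings the sequence back to the route at 6.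

Step 2 (enantioselective cyclisation). The risks are moderate ee, partly cyclised material and losses on enrichment. The fallback sets out from 4 and replaces asymmetric induction by resolution. Cyclisation with an achiral superacid (ClSO3H, 2-nitropropane, −78 °C) gives the racemic δ-lactone F3. Saponification (KOH, aq MeOH), cold acidification to the hydroxy acid, salt formation with 1-phenylethylamine (using the enantiomer that crystallises with the required acid) and fractional crystallisation give the 1-phenylethylammonium salt of the ent-series hydroxy acid F4. Acidification and warming in toluene relactonise it, and the route is rejoined at 5.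

Step 7 (Negishi coupling with the acetoxymethylzinc reagent). The risks are limited stability and slow transmetalation of the α-acyloxy zinc species, and protodezincation. The fallback sets out from 11 and installs a protected hydroxymethyl group instead. Suzuki–Miyaura coupling with potassium (4-methoxybenzyloxy)methyltrifluoroborate (Pd(OAc)2/RuPhos, Cs2CO3, dioxane–H2O, 80 °C) gives the PMB ether F5. DDQ (CH2Cl2/pH 7 buffer, 0 °C) releases the (Z)-hydroxy ester F6, which is acetylated at once in the cold (Ac2O, pyridine, DMAP, 0 °C) before it can lactonise, and the route is rejoined at 14.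

**Further compounds**
F1 | step 3 | (5R,8S,9S,10R)-2-oxo-14,15,16-trinorlabdan-13,8-olide | O=C1CC[C@@H]2[C@](C)(CC[C@@H]3C(C)(C)CC(=O)C[C@]32C)O1
F2 | step 3 | (2R,5R,8S,9S,10R)-2-hydroxy-14,15,16-trinorlabdan-13,8-olide (equatorial OH) | O=C1CC[C@@H]2[C@](C)(CC[C@@H]3C(C)(C)C[C@@H](O)C[C@]32C)O1
F3 | step 2 | racemic δ-lactone (1:1 mixture of 5 and its mirror image) | O=C1CC[C@@H]2[C@](C)(CC[C@@H]3C(C)(C)CCC[C@]32C)O1.O=C1CC[C@H]2[C@@](C)(CC[C@H]3C(C)(C)CCC[C@@]32C)O1
F4 | step 2 | 1-phenylethylammonium (5R,8S,9S,10R)-8-hydroxy-14,15,16-trinorlabdan-13-oate (hand of the amine not drawn) | [O-]C(=O)CC[C@@H]1[C@@](C)(O)CC[C@@H]2C(C)(C)CCC[C@]21C.CC(c1ccccc1)[NH3+]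
F5 | step 7 | tert-butyl (2R,5R,9R,10R,13Z)-2-methoxy-16-(4-methoxybenzyloxy)labda-8(17),13-dien-15-oate | CC(C)(C)OC(=O)/C=C(\COCc1ccc(OC)cc1)CC[C@@H]1C(=C)CC[C@@H]2C(C)(C)C[C@@H](OC)C[C@]21C
F6 | step 7 | tert-butyl (2R,5R,9R,10R,13Z)-16-hydroxy-2-methoxylabda-8(17),13-dien-15-oate | CC(C)(C)OC(=O)/C=C(\CO)CC[C@@H]1C(=C)CC[C@@H]2C(C)(C)C[C@@H](OC)C[C@]21C
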